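The vessel is closed, stirred and isothermal, with E held at constant pressure above a charge of solid Q, and nothing is dissolved at the start.

| setting | zeta | beta | south-west | north-east |
|---|---|---|---|---|
| Q | 0.013 M | 0.052 M | 0.026 M | 0.026 M |
| E | 2.5 mM (held) | 2.5 mM (held) | 2.5 mM (held) | 2.5 mM (held) |
| remark | run made earlier | run made earlier |  |  |
| time |  |  | 15 min | 30 min |

- zeta (time / min: D / %): 2.00: 9.0; 3.00: 16.8; 5.00: 32.5; 8.00: 56.2; 15.0: 88.9; 25.0: 89.7
- beta (time / min: D / %): 2.00: 2.2; 3.00: 4.2; 5.00: 8.2; 8.00: 14.0; 15.0: 27.8; 25.0: 47.4

(readings scatter by 0.3 percentage points)

- the earlier runs were read with a standard deviation of 0.3 percentage points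
- at the start none of Q is in solution
- at the start none of E is in solution
- what has only dissolved of Q counts as not reacted
- a reading or a percentage of D counts all its forms, free or not

- the winner by amount of D, in percent of the Q charged; "neither" if no more than 2 percentage points parts them (south-west / north-east / neither)
- how much D is there at the end, in percent of the Q charged: south-west
- how much D is there at the end, in percent of the Q charged: north-east

Counted in concentration, the zeta and beta runs hold nearly the same D at 8.00 min, 7.31 mM against 7.28 mM, so the early rate does not follow the charge: these readings look zero order in Q. The beta run gives a straight line of 1.02 mM/min after a lag of 0.816 min, and the zeta run levels off, with a last reading of 89.7 % of its charge. Taking that share as the ceiling, the reckoning here gives both new flasks 23.7 min as the crossing time: the lag plus the time the line needs to reach the ceiling.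

"Neither" needs south-west within 2 percentage points of the ceiling, so a crossing near 15 min, but it stands 1.58 times later. On the line, south-west reaches 55.6 %. A ceiling of 95 % moves the crossing to 25.1 min, still earlier than the 30 min of north-east.

The forecast names north-east, with 55.3 % (53.5 % to 57 %) for south-west, slightly below the figure here, and 89.7 % (86.5 % to 95 %) for north-east, holding that “the ceiling looks like a fraction of the charge”.

The flask gives 89.0 % for north-east and 56.0 % for south-west, so north-east leads, and its steps are these.

    Q ⇌ Z, rate k1*(cs1 - [Z]) while solid is left; crystals form when [Z] > cs1 (solubility = 9.40 mM, k = 0.00240 /s)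
    Z + G → D (k = 5.60 /M/s)
    2 Z → X (k = 0.670 /M/s)
    L ⇌ D, rate k4*(cs4 - [D]) while solid is left; crystals form when [D] > cs4 (solubility = 11.0 mM, k = 1.30 /s)
    E ⇌ G, rate k5*(csat - [G]) (kL = 0.140 /s)

North-east stopped at 12 min, earlier than the crossing, stands at 44.1 %, and the line gives 43.8 %. At 11.0 min in north-east, Z is in steady state, made 1.00 times as fast as it is used up, with a half-life towards D of 0.87 min, far shorter than the crossing time of 23.7 min. By 30.0 min, north-east holds Q at 0 %, Z at 0.00626 % and X at 11.0 %.

The earlier runs and the new flask are simulated with constants of no real substance; scatter was added.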